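**Plan**

- Retrosynthesis (zeylenone numbering: C1 = tertiary carbinol carrying C7H2OBz, C2–OAc, C3–OBz, C4=C5, C6 = ketone): the ester C–O bonds at O2 and O3 and the C4=C5 double bond are removed first, then the ring bond C1–C6 is cut, then the chain bond C2–C3.
- Enabling feature: the tertiary α-ketol C1(OH)–C6(=O) of the six-membered ring. In an open chain both atoms are carbonyl carbons (ketone C1, aldehyde C6), and carbene umpolung of C6 lets them join.
- Forward: an aldolase joins dihydroxyacetone (C7, C1, C2) to pent-4-enal (C3 to C6) at C2–C3; primary benzoylation, acetonide formation and ozonolysis give the keto aldehyde; the only ring closes at C1–C6; dehydrogenation, deprotection and two acylations complete the target.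
- Stereochemistry: C2 (S) and C3 (R) are set by the enzyme. C1 (S) is relayed from them through the trans-fused dioxolane in the chair transition state of the ring closure, reinforced by the chiral triazolylidene. No later step touches these centers.

Key step: step 5

Assumption: of the two antipodes of the aminoindanol-derived triazolium salt, the one matched with the chair preference of the substrate at C1 is found in a first screen, and the route is written for it.

**Route**

Step 1
Reactants: 1 dihydroxyacetone, 2 pent-4-enal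
Product: 3 (3S,4R)-1,3,4-trihydroxyoct-7-en-2-one
Conditions: class I aldolase (the one from a screening panel that gives the (3S,4R) adduct), 1 (1.5 equiv), triethanolamine buffer pH 7.5, DMF (15% v/v), 25 °C
Reagents that add atoms: none
Why: Enzymatic aldol addition: the active-site lysine enamine of dihydroxyacetone adds to the aldehyde with the D-threo sense imposed by the protein, which forms the C2–C3 bond and sets C2 (3S in the octenone) and C3 (4R) together.

Step 2
Reactants: 3 (3S,4R)-1,3,4-trihydroxyoct-7-en-2-one, 4 benzoyl chloride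
Product: 5 (3S,4R)-3,4-dihydroxy-2-oxooct-7-en-1-yl benzoate
Conditions: 4 (1.05 equiv), 2,4,6-collidine, CH2Cl2, −40 °C
Reagents that add atoms: none
Why: Kinetically controlled O-acylation of the primary hydroxyl, the least hindered of the three, with a hindered weak base at low temperature so that the α-ketol neither enolises nor suffers acyl migration.

Step 3
Reactants: 5 (3S,4R)-3,4-dihydroxy-2-oxooct-7-en-1-yl benzoate, 6 2,2-dimethoxypropane
Product: 7 2-[(4S,5R)-5-(but-3-en-1-yl)-2,2-dimethyl-1,3-dioxolan-4-yl]-2-oxoethyl benzoate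
Conditions: 6 (3 equiv), pyridinium p-toluenesulfonate (5 mol%), CH2Cl2, 23 °C
Reagents that add atoms: none
Why: Acid-catalysed transacetalisation: the threo diol, the only two hydroxyls left, closes to the unstrained trans-4,5-disubstituted dioxolane without touching either stereocenter.

Step 4
Reactants: 7 2-[(4S,5R)-5-(but-3-en-1-yl)-2,2-dimethyl-1,3-dioxolan-4-yl]-2-oxoethyl benzoate
Product: 9 2-[(4S,5R)-2,2-dimethyl-5-(3-oxopropyl)-1,3-dioxolan-4-yl]-2-oxoethyl benzoate, via secondary ozonide 8 (not isolated)
Conditions: O3, CH2Cl2, −78 °C; then PPh3, −78 to 23 °C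
Reagents that add atoms: ozone, O=[O+][O-]
Why: Ozonolysis (Criegee mechanism) of the only alkene and phosphine reduction of the ozonide should give the aldehyde, since benzoate, ketone and acetonide are inert to ozone at −78 °C and the ozonide carbon is a transient stereocenter of no consequence.

Step 5
Reactants: 9 2-[(4S,5R)-2,2-dimethyl-5-(3-oxopropyl)-1,3-dioxolan-4-yl]-2-oxoethyl benzoate
Product: 10 [(3aS,4S,7aR)-4-hydroxy-2,2-dimethyl-5-oxohexahydro-1,3-benzodioxol-4-yl]methyl benzoate
Conditions: cis-2-(pentafluorophenyl)-5a,10b-dihydro-4H,6H-indeno[2,1-b][1,2,4]triazolo[4,3-d][1,4]oxazin-2-ium tetrafluoroborate (20 mol%, the matched enantiomer), iPr2NEt (20 mol%), toluene (0.05 M), 23 °C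
Reagents that add atoms: none
Why: iPr2NEt frees the triazolylidene, which adds to the unhindered aldehyde C6; proton transfer gives the enaminol (Breslow intermediate), whose C6 attacks ketone C1 as the enol proton passes to the developing alkoxide, and loss of the carbene releases the ketol. The closest known reaction type is the carbene-catalysed intramolecular crossed aldehyde–ketone benzoin reaction that gives 2-alkyl-2-hydroxycyclohexanones. The cyclohexanone ring closes in the 6-exo-trig mode. C1, the only new stereocenter, is controlled by the trans-fused dioxolane: in the chair transition state both ring oxygens are equatorial, the C2–O bond lies anti to the forming C1–C6 bond (polar Felkin–Anh arrangement) and CH2OBz takes the equatorial site, so the hydroxyl ends axial and cis to O2, and the catalyst enantiomer is the one expected to attack the same ketone face. The step needs donor–acceptor chemoselectivity, which is secured because only the aldehyde can form the enaminol and the ketone, flanked by two oxygenated carbons, is the stronger electrophile, while ring closure at 0.05 M should outrun dimerisation. It also needs C2 and O3 to survive, which the weak amine base in a non-polar solvent at ambient temperature should allow.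

Step 6
Reactants: 10 [(3aS,4S,7aR)-4-hydroxy-2,2-dimethyl-5-oxohexahydro-1,3-benzodioxol-4-yl]methyl benzoate
Product: 11 [(3aS,4S,7aR)-2,2-dimethyl-4,5-bis(trimethylsilyloxy)-3a,4,7,7a-tetrahydro-1,3-benzodioxol-4-yl]methyl benzoate
Conditions: Me3SiOTf (2.5 equiv), Et3N (4 equiv), CH2Cl2, 0 °C
Reagents that add atoms: trimethylsilyl trifluoromethanesulfonate, C[Si](C)(C)OS(=O)(=O)C(F)(F)F
Why: Soft enolisation with O-silylation: the ketone can enolise only toward C5 because C1 is quaternary, and the tertiary hydroxyl is capped in the same operation without an alkoxide being formed, which avoids α-ketol rearrangement and benzoyl migration.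

Step 7
Reactants: 11 [(3aS,4S,7aR)-2,2-dimethyl-4,5-bis(trimethylsilyloxy)-3a,4,7,7a-tetrahydro-1,3-benzodioxol-4-yl]methyl benzoate
Product: 12 [(3aS,4S,7aR)-2,2-dimethyl-5-oxo-4-(trimethylsilyloxy)-3a,4,5,7a-tetrahydro-1,3-benzodioxol-4-yl]methyl benzoate
Conditions: Pd(OAc)2 (1.1 equiv), MeCN, 23 °C
Reagents that add atoms: none
Why: Saegusa–Ito oxidation: the silyl enol ether hands its enolate to divalent palladium and β-hydride elimination from C4 should give the C4–C5 enone with release of zerovalent palladium, the three stereocenters not being involved.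

Step 8
Reactants: 12 [(3aS,4S,7aR)-2,2-dimethyl-5-oxo-4-(trimethylsilyloxy)-3a,4,5,7a-tetrahydro-1,3-benzodioxol-4-yl]methyl benzoate
Product: 13 [(1S,5R,6S)-1,5,6-trihydroxy-2-oxocyclohex-3-en-1-yl]methyl benzoate
Conditions: CF3CO2H–H2O (9:1), 0 °C
Reagents that add atoms: none
Why: Acid-catalysed hydrolysis of the strained trans-fused isopropylidene acetal and of the tertiary trimethylsilyl ether; the benzoate, the enone and the stereocenters should be stable to cold aqueous acid.

Step 9
Reactants: 13 [(1S,5R,6S)-1,5,6-trihydroxy-2-oxocyclohex-3-en-1-yl]methyl benzoate, 4 benzoyl chloride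
Product: 14 zeylenone, [(1S,5R,6S)-5-(benzoyloxy)-1,6-dihydroxy-2-oxocyclohex-3-en-1-yl]methyl benzoate
Conditions: 4 (1.1 equiv), pyridine, CH2Cl2, −30 °C
Reagents that add atoms: none
Why: Kinetically controlled O-acylation: the allylic C3 hydroxyl is the most accessible, the C2 hydroxyl being flanked by the quaternary C1 and the tertiary C1 hydroxyl being unreactive, so one equivalent of acyl chloride at low temperature should give the 3-O-benzoate.

Step 10
Reactants: 14 zeylenone, 15 acetic anhydride
Product: 16 2-O-acetylzeylenone, [(1S,5R,6S)-6-(acetyloxy)-5-(benzoyloxy)-1-hydroxy-2-oxocyclohex-3-en-1-yl]methyl benzoate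
Conditions: 15 (1.5 equiv), pyridine, 4-(dimethylamino)pyridine (5 mol%), CH2Cl2, 0 °C
Reagents that add atoms: none
Why: Nucleophile-catalysed acetylation of the only remaining secondary hydroxyl (C2); the hindered tertiary C1 hydroxyl should not acylate under these conditions.

**Compound list**

1 | dihydroxyacetone | OCC(=O)CO | starting material
2 | pent-4-enal | C=CCCC=O | starting material
3 | (3S,4R)-1,3,4-trihydroxyoct-7-en-2-one | OCC(=O)[C@@H](O)[C@H](O)CCC=C | intermediate
4 | benzoyl chloride | O=C(Cl)c1ccccc1 | starting material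
5 | (3S,4R)-3,4-dihydroxy-2-oxooct-7-en-1-yl benzoate | O=C(OCC(=O)[C@@H](O)[C@H](O)CCC=C)c1ccccc1 | intermediate
6 | 2,2-dimethoxypropane | COC(C)(C)OC | starting material
7 | 2-[(4S,5R)-5-(but-3-en-1-yl)-2,2-dimethyl-1,3-dioxolan-4-yl]-2-oxoethyl benzoate | C=CCC[C@H]1OC(C)(C)O[C@@H]1C(=O)COC(=O)c1ccccc1 | intermediate
8 | secondary ozonide, 2-[(4S,5R)-2,2-dimethyl-5-[2-(1,2,4-trioxolan-3-yl)ethyl]-1,3-dioxolan-4-yl]-2-oxoethyl benzoate (both epimers at the trioxolane carbon; not isolated) | C1OC(CC[C@H]2OC(C)(C)O[C@@H]2C(=O)COC(=O)c3ccccc3)OO1 | intermediate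
9 | 2-[(4S,5R)-2,2-dimethyl-5-(3-oxopropyl)-1,3-dioxolan-4-yl]-2-oxoethyl benzoate (keto aldehyde; ketone = C1, aldehyde = C6) | O=CCC[C@H]1OC(C)(C)O[C@@H]1C(=O)COC(=O)c1ccccc1 | intermediate
10 | [(3aS,4S,7aR)-4-hydroxy-2,2-dimethyl-5-oxohexahydro-1,3-benzodioxol-4-yl]methyl benzoate (ketol; C1 hydroxyl cis to O2, dioxolane trans-fused) | O=C1CC[C@H]2OC(C)(C)O[C@@H]2[C@@]1(O)COC(=O)c1ccccc1 | intermediate
11 | [(3aS,4S,7aR)-2,2-dimethyl-4,5-bis(trimethylsilyloxy)-3a,4,7,7a-tetrahydro-1,3-benzodioxol-4-yl]methyl benzoate (C5=C6 silyl enol ether, C1 silyl ether) | C[Si](C)(C)OC1=CC[C@H]2OC(C)(C)O[C@@H]2[C@@]1(O[Si](C)(C)C)COC(=O)c1ccccc1 | intermediate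
12 | [(3aS,4S,7aR)-2,2-dimethyl-5-oxo-4-(trimethylsilyloxy)-3a,4,5,7a-tetrahydro-1,3-benzodioxol-4-yl]methyl benzoate (C4=C5 enone) | O=C1C=C[C@H]2OC(C)(C)O[C@@H]2[C@@]1(O[Si](C)(C)C)COC(=O)c1ccccc1 | intermediate
13 | [(1S,5R,6S)-1,5,6-trihydroxy-2-oxocyclohex-3-en-1-yl]methyl benzoate | O[C@H]1[C@H](O)C=CC(=O)[C@]1(O)COC(=O)c1ccccc1 | intermediate
14 | zeylenone, [(1S,5R,6S)-5-(benzoyloxy)-1,6-dihydroxy-2-oxocyclohex-3-en-1-yl]methyl benzoate | O[C@H]1[C@H](OC(=O)c2ccccc2)C=CC(=O)[C@]1(O)COC(=O)c1ccccc1 | intermediate
15 | acetic anhydride | CC(=O)OC(C)=O | starting material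
16 | 2-O-acetylzeylenone, [(1S,5R,6S)-6-(acetyloxy)-5-(benzoyloxy)-1-hydroxy-2-oxocyclohex-3-en-1-yl]methyl benzoate | CC(=O)O[C@H]1[C@H](OC(=O)c2ccccc2)C=CC(=O)[C@]1(O)COC(=O)c1ccccc1 | target

**Step count and risks**

Total: 10 steps. Longest linear sequence: 10 steps (1 or 2 to 16).

Step 5 (ring closure). What may go wrong: attack on the wrong face of ketone C1, so that CH2OBz ends axial, or enolisation next to the ketone under the carbene/amine conditions (epimerisation at C2, β-elimination of O3, aldol side reactions) outrunning carbene turnover. The fallback replaces carbene umpolung by nitronate umpolung with a reversible, thermodynamically controlled ring closure; it sets out from 9 and comes back at 10.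
- The aldehyde of 9 alone would be reduced with NaBH(OAc)3 (benzene, 23 °C), which leaves the ketone, to 2-[(4S,5R)-5-(3-hydroxypropyl)-2,2-dimethyl-1,3-dioxolan-4-yl]-2-oxoethyl benzoate F1.
- I2, PPh3 and imidazole in CH2Cl2 would give 2-[(4S,5R)-5-(3-iodopropyl)-2,2-dimethyl-1,3-dioxolan-4-yl]-2-oxoethyl benzoate F2.
- AgNO2 in Et2O would give 2-[(4S,5R)-2,2-dimethyl-5-(3-nitropropyl)-1,3-dioxolan-4-yl]-2-oxoethyl benzoate F3.
- A catalytic amount of 1,8-diazabicyclo[5.4.0]undec-7-ene in MeCN would close the C1–C6 bond by intramolecular Henry addition to [(3aS,4S,7aR)-4-hydroxy-2,2-dimethyl-5-nitrohexahydro-1,3-benzodioxol-4-yl]methyl benzoate F4. The reversible addition should settle on the chair with CH2OBz and NO2 equatorial and the C1 hydroxyl axial, cis to O2.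
- An oxidative Nef reaction (KOtBu, THF, −40 °C, then dimethyldioxirane in acetone) would turn the nitro-bearing carbon into the C6 ketone and give 10.

Step 1 (aldolase). What may go wrong: poor binding and low solubility of a hydrophobic acceptor that lacks a polar group, and gradual loss of enzyme activity through imine formation with the aldehyde, so that conversion stalls. The fallback is an amine-organocatalysed syn-aldol of protected dihydroxyacetone; it sets out from 1 and comes back at 3.
- 1 would be silylated (tBuMe2SiCl, imidazole, DMF) to 1,3-bis(tert-butyldimethylsilyloxy)propan-2-one F5.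
- Its hydrogen-bonded (Z)-enamine with O-tert-butyl-D-threonine (20 mol%, 5-methyl-1H-tetrazole, wet N-methylpyrrolidone, 4 °C) would add to 2 to give the syn adduct (3S,4R)-1,3-bis(tert-butyldimethylsilyloxy)-4-hydroxyoct-7-en-2-one F6. The D-amino acid is taken because the (Z)-enamine of the L-series catalyst is expected to deliver the (3R,4S) antipode.
- HF·pyridine in THF would remove both silyl groups and give 3.

Step 9 (C3 benzoylation). What may go wrong: insufficient discrimination between the two secondary hydroxyls, leading to benzoylation at O2, double benzoylation or base-promoted benzoyl migration from O3 to O2. The fallback masks the cis C1/C2 diol temporarily; it sets out from 13 and comes back at 14.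
- Phenylboronic acid (toluene, molecular sieves, 23 °C) would condense with the cis C1/C2 diol of 13 to the cyclic boronate [(3aS,7R,7aS)-7-hydroxy-4-oxo-2-phenyl-7,7a-dihydro-1,3,2-benzodioxaborol-3a(4H)-yl]methyl benzoate F7, in which only the C3 hydroxyl is free.
- Benzoyl chloride 4 and pyridine would give [(3aS,7R,7aS)-7-(benzoyloxy)-4-oxo-2-phenyl-7,7a-dihydro-1,3,2-benzodioxaborol-3a(4H)-yl]methyl benzoate F8.
- Exchange with pinacol in CH2Cl2 would free the C1/C2 diol and give 14.

**Further compounds**

F1 | step 5 | 2-[(4S,5R)-5-(3-hydroxypropyl)-2,2-dimethyl-1,3-dioxolan-4-yl]-2-oxoethyl benzoate | OCCC[C@H]1OC(C)(C)O[C@@H]1C(=O)COC(=O)c1ccccc1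
F2 | step 5 | 2-[(4S,5R)-5-(3-iodopropyl)-2,2-dimethyl-1,3-dioxolan-4-yl]-2-oxoethyl benzoate | ICCC[C@H]1OC(C)(C)O[C@@H]1C(=O)COC(=O)c1ccccc1
F3 | step 5 | 2-[(4S,5R)-2,2-dimethyl-5-(3-nitropropyl)-1,3-dioxolan-4-yl]-2-oxoethyl benzoate | O=[N+]([O-])CCC[C@H]1OC(C)(C)O[C@@H]1C(=O)COC(=O)c1ccccc1
F4 | step 5 | [(3aS,4S,7aR)-4-hydroxy-2,2-dimethyl-5-nitrohexahydro-1,3-benzodioxol-4-yl]methyl benzoate (both epimers at the nitro-bearing carbon) | O=[N+]([O-])C1CC[C@H]2OC(C)(C)O[C@@H]2[C@@]1(O)COC(=O)c1ccccc1
F5 | step 1 | 1,3-bis(tert-butyldimethylsilyloxy)propan-2-one | CC(C)(C)[Si](C)(C)OCC(=O)CO[Si](C)(C)C(C)(C)C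
F6 | step 1 | (3S,4R)-1,3-bis(tert-butyldimethylsilyloxy)-4-hydroxyoct-7-en-2-one | CC(C)(C)[Si](C)(C)OCC(=O)[C@@H](O[Si](C)(C)C(C)(C)C)[C@H](O)CCC=C
F7 | step 9 | [(3aS,7R,7aS)-7-hydroxy-4-oxo-2-phenyl-7,7a-dihydro-1,3,2-benzodioxaborol-3a(4H)-yl]methyl benzoate | c1ccccc1B2O[C@H]3[C@H](O)C=CC(=O)[C@]3(O2)COC(=O)c1ccccc1
F8 | step 9 | [(3aS,7R,7aS)-7-(benzoyloxy)-4-oxo-2-phenyl-7,7a-dihydro-1,3,2-benzodioxaborol-3a(4H)-yl]methyl benzoate | c1ccccc1B2O[C@H]3[C@H](OC(=O)c4ccccc4)C=CC(=O)[C@]3(O2)COC(=O)c1ccccc1
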